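The runs are calculated with constants of no real substance, noise included.

Slowness is what I read first: X turns into L slowly in these flasks, so the question is how much L stands at the time asked.

the same everywhere: X 200 mM; E 1.00 mM
- amber: G 300 mM
- violet: G 900 mM
- green: G 300 mM; L 60.0 mM
- ochre: G 300 mM; time 57 min

| run | time / min | [L] / mM |
|---|---|---|
| amber run | 0.68 | 4.1 |
| amber run | 2.1 | 11.0 |
| amber run | 4.0 | 23.1 |
| amber run | 6.3 | 36.9 |
| amber run | 9.0 | 49.7 |
| amber run | 12 | 64.2 |
| amber run | 15 | 74.4 |
| amber run | 19 | 91.3 |
| violet run | 0.68 | 8.4 |
| violet run | 2.1 | 28.3 |
| violet run | 4.0 | 52.0 |
| violet run | 6.3 | 78.7 |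
| violet run | 9.0 | 102.1 |
| violet run | 12 | 128.7 |
| violet run | 15 | 148.2 |
| violet run | 19 | 167.5 |
| green run | 0.68 | 65.1 |
| green run | 2.1 | 72.7 |
| green run | 4.0 | 83.1 |
| green run | 6.3 | 95.8 |
| green run | 9.0 | 109.9 |
| green run | 12 | 123.2 |
| green run | 15 | 137.8 |
| green run | 19 | 151.9 |

(readings scatter by 1 mM)

1. the power of [G] that the first rate follows, about the charge of the amber run; measure it at two percent of X made into L
2. L in the ochre run at 57 min, as a share of the X charged
3. which of these the readings show (nothing beyond the main steps / the second partner is lost in pairs / the two partners rest in a complex / the substrate ties up the catalyst)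

- Overall: X + G -> L, with E as catalyst.
- Constant volume, constant temperature.
- Bound and free are read together.
- "The second partner" is G.
- An order is taken over about fifteen percent of the charge, up and down.

1. I start with a balance. X is the limiting reagent, charged at 200 mM against 300 mM of G. Each L takes one X, so in the amber run [X] is the charge minus [L].

2. In the amber run [X] goes from 126 mM at 15 min to 109 mM at 19 min, which gives 19.2 min. I call this the late halving time: the time in which [X] would fall to half at the pace of a stretch, which is the stretch's length times ln(2), divided by the ln of the ratio of [X] at its two ends. It is a reading and carries their scatter.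

3. The first rung of my ladder is the end of the violet run, where the same measure gives 5.95 min. The start of the violet run, with 52.0 mM of L made by 4.0 min, gives a slower 9.21 min.

4. The next rung is the amber run. Its start, with 49.7 mM of L made by 9.0 min, gives 21.8 min, slower than its late 19.2 min, although [G] falls along with [X]. So in the violet and amber runs the halving time shortens as [X] falls, and I choose X tying up E.

5. The green run has made 91.9 mM of new L by 19 min, and the amber run has made 91.3 mM by then, so I leave the added L off my ladder.

6. The last rung is the question. The ochre charge equals the amber charge, so I take the amber reading at 19 min and hold the late halving time over the remaining 38.0 min, which is 1.98 halvings. That gives me 86.2 %.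

7. The forecast says 93.5 %, higher than mine, with an order of 0.84 in G and the verdict nothing beyond the main steps: “No extra loss or resting state is needed.”

The simulation gives an order of 0.86, 89.0 % in the ochre run, and the verdict the substrate ties up the catalyst.

    E + G ⇌ EG, settled at all times (5.220 /M)
    EG + X → L + E (205.8 /M/min)
    E + X ⇌ EX, settled at all times (40.30 /M)

From 19 min to 57 min the ochre run's halving time comes to 16.4 min, shorter than the late amber 19.2 min. The main reason for the shortfall from full conversion is the association of E + X to EX. Without that association the ochre run reaches 99.1 % at 57 min, and its halving time over the whole run is 8.39 min, against 17.9 min with it.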